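**Strategy**

The cyclopentane ring is read as a cyclised geranyl chain. Its tertiary carbinol C(CH3)(OH) is the oxygen-bearing carbon of a 2,3-epoxide, the neighbouring ring CH (which carries the CH2–aryl arm) is the carbon next to an ester, and the isopropenyl-bearing ring CH is C6 of the 6,7-olefin; the ring bond between these two CH carbons is the disconnection. One titanocene-mediated radical cyclisation of an acyclic (2S,3R)-epoxygeranate opens the epoxide, closes the ring 5-exo, sets both new ring stereocentres from the Sharpless-derived carbinol carbon and creates the isopropenyl group. Reduction to the aldehyde, reductive alkylation of an acylphloroglucinol and palladium-catalysed dearomative prenylation finish the target.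

Key step: step 4

Assumption: the target is written as one enol tautomer of a 2-acylcyclohexane-1,3,5-trione; the tautomers interconvert, and the descriptor R at the quaternary ring carbon refers to the written form.
Remark on step 4: the titanium hydride left by the terminating hydrogen abstraction is taken to be recycled by Me3SiCl (as Me3SiH) and Mn.

**Route**

Step 1
Reactants: 1 geraniol, (2E)-3,7-dimethylocta-2,6-dien-1-ol
Product: 2 [(2R,3R)-3-methyl-3-(4-methylpent-3-en-1-yl)oxiran-2-yl]methanol
Conditions: Ti(OiPr)4 (5 mol %), D-(−)-diethyl tartrate (6 mol %), tBuOOH (2 equiv), 4 Å MS, CH2Cl2, −20 °C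
Reagents that add atoms: tert-butyl hydroperoxide (CC(C)(C)OO)
Why: Katsuki–Sharpless asymmetric epoxidation; only the allylic olefin binds the titanium–tartrate–peroxide complex, and the D-tartrate should deliver oxygen to the face that makes the methyl-bearing epoxide carbon R (the future tertiary carbinol), leaving the 6,7-olefin untouched.

Step 2
Reactants: 2 [(2R,3R)-3-methyl-3-(4-methylpent-3-en-1-yl)oxiran-2-yl]methanol
Product: 4 (2S,3R)-3-methyl-3-(4-methylpent-3-en-1-yl)oxirane-2-carboxylic acid, via epoxy aldehyde 3 (not isolated)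
Conditions: TEMPO (0.2 equiv), PhI(OAc)2 (2.2 equiv), MeCN/H2O 1:1, 0 → 20 °C
Reagents that add atoms: water (O)
Why: oxoammonium (TEMPO) oxidation of the primary alcohol to the aldehyde and, through its hydrate, to the acid; the epoxide and the isolated trisubstituted olefin should survive, and no stereocentre is touched (only the descriptor at C2 changes with the new priorities).

Step 3
Reactants: 4 (2S,3R)-3-methyl-3-(4-methylpent-3-en-1-yl)oxirane-2-carboxylic acid
Product: 5 methyl (2S,3R)-3-methyl-3-(4-methylpent-3-en-1-yl)oxirane-2-carboxylate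
Conditions: MeI (1.5 equiv), K2CO3 (1.5 equiv), DMF, 0 → 20 °C
Reagents that add atoms: iodomethane (CI)
Why: SN2 O-methylation of the carboxylate under mild base, which avoids the acid and heat that would decarboxylate a glycidic acid.

Step 4
Reactants: 5 methyl (2S,3R)-3-methyl-3-(4-methylpent-3-en-1-yl)oxirane-2-carboxylate
Product: 6 methyl (1S,2R,5R)-2-methyl-5-(prop-1-en-2-yl)-2-[(trimethylsilyl)oxy]cyclopentane-1-carboxylate
Conditions: Cp2TiCl2 (0.2 equiv), Mn dust (8 equiv), Me3SiCl (4 equiv), 2,4,6-collidine (7 equiv), THF (0.02 M), 25 °C, slow addition of 5 over 6 h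
Reagents that add atoms: chlorotrimethylsilane (C[Si](C)(C)Cl)
Why: Cp2TiCl (trivalent titanium, formed in situ from Cp2TiCl2 and Mn) binds the epoxide oxygen and homolyses the C2–O bond, because only that cleavage gives a radical conjugated with the ester; the oxygen stays on C3 as a bulky titanium alkoxide. The closest known reaction type is the titanocene-mediated reductive epoxide opening with radical cyclisation (Nugent–RajanBabu reaction), run here in its catalytic, aprotic Me3SiCl/collidine form. The α-ester radical closes the cyclopentane by 5-exo-trig attack on the trisubstituted 6,7-olefin, and the tertiary radical so formed loses a methyl hydrogen to a second Cp2TiCl to give the isopropenyl group. In the chair-like transition state the titanium alkoxide, the largest group on the carbinol carbon, sits pseudo-equatorial and chelates the ester carbonyl, so the olefin terminus adds trans to oxygen; this fixes the isopropenyl-bearing carbon relative to the Sharpless-derived carbinol carbon. The ester-bearing carbon should form trans to the isopropenyl group and cis to oxygen, which is also its thermodynamic arrangement. The step needs cyclisation to outrun reduction of the α-ester radical, which the low steady-state concentration of trivalent titanium (catalytic loading, slow addition) should secure, and 5-exo rather than 6-endo closure, which formation of the tertiary radical secures.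

Step 5
Reactants: 6 methyl (1S,2R,5R)-2-methyl-5-(prop-1-en-2-yl)-2-[(trimethylsilyl)oxy]cyclopentane-1-carboxylate
Product: 7 (1S,2R,5R)-2-methyl-5-(prop-1-en-2-yl)-2-[(trimethylsilyl)oxy]cyclopentane-1-carbaldehyde
Conditions: iBu2AlH (DIBAL-H, 1.1 equiv), CH2Cl2, −78 °C; Rochelle-salt work-up
Reagents that add atoms: none
Why: partial reduction of the ester through the aluminium hemiacetal that is stable at −78 °C; the silyl ether blocks retro-aldol cleavage, and the α-centre, trans to both neighbouring carbon substituents, is already the thermodynamic one.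

Step 6
Reactants: 8 (2S)-2-methylbutanoic acid; 9 2-methylbenzene-1,3,5-triol (2-methylphloroglucinol)
Product: 11 (2S)-2-methyl-1-(2,4,6-trihydroxy-3-methylphenyl)butan-1-one, via acid chloride 10 (not isolated)
Conditions: (COCl)2 (1.1 equiv), DMF (cat.), CH2Cl2, 0 → 20 °C; then 9, AlCl3 (3 equiv), PhNO2/CH2Cl2, 0 → 20 °C; aqueous HCl work-up
Reagents that add atoms: none
Why: Friedel–Crafts C-acylation of the symmetrical triol, whose two free ring positions are equivalent, so one regioisomer should form; the low temperature is chosen to limit enolisation of the α-stereocentre.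

Step 7
Reactants: 7 (1S,2R,5R)-2-methyl-5-(prop-1-en-2-yl)-2-[(trimethylsilyl)oxy]cyclopentane-1-carbaldehyde; 11 (2S)-2-methyl-1-(2,4,6-trihydroxy-3-methylphenyl)butan-1-one
Product: 13 (2S)-1-(2,4,6-trihydroxy-3-{[(1S,2R,5R)-2-hydroxy-2-methyl-5-(prop-1-en-2-yl)cyclopentyl]methyl}-5-methylphenyl)-2-methylbutan-1-one, via silyl ether 12 (not isolated)
Conditions: L-proline (0.2 equiv), Hantzsch ester (diethyl 2,6-dimethyl-1,4-dihydropyridine-3,5-dicarboxylate, 1.2 equiv), CH2Cl2, 25 °C; then PPTS (0.1 equiv), MeOH, 25 °C
Reagents that add atoms: none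
Why: three-component reductive alkylation: the only free ring CH of 11 attacks the proline iminium (Mannich/Knoevenagel type), loss of proline gives an ortho-quinone methide, and the Hantzsch ester reduces it to the CH2 link; the trans placement of the aldehyde and the isopropenyl group keeps the quinone methide from an internal cycloaddition, and acid-catalysed methanolysis then removes the silyl group.

Step 8
Reactants: 13 (2S)-1-(2,4,6-trihydroxy-3-{[(1S,2R,5R)-2-hydroxy-2-methyl-5-(prop-1-en-2-yl)cyclopentyl]methyl}-5-methylphenyl)-2-methylbutan-1-one; 14 tert-butyl 3-methylbut-2-en-1-yl carbonate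
Product: 15 (6R)-3,5-dihydroxy-4-{[(1S,2R,5R)-2-hydroxy-2-methyl-5-(prop-1-en-2-yl)cyclopentyl]methyl}-6-methyl-2-[(2S)-2-methylbutanoyl]-6-(3-methylbut-2-en-1-yl)cyclohexa-2,4-dien-1-one (CNP0299585.2)
Conditions: Pd2(dba)3·CHCl3 (2.5 mol %), DACH-phenyl Trost ligand (7.5 mol %), 14 (1.2 equiv), THF, 0 °C
Reagents that add atoms: none
Why: Tsuji–Trost asymmetric allylic dearomatisation: the phenoxide attacks the unsubstituted terminus of the prenyl–palladium complex through the methyl-bearing ring carbon, which is less hindered than the carbon bearing the β-branched cyclopentylmethyl group; O-allylation is reversible under zerovalent palladium, and the quaternary stereocentre is set by the chiral ligand (catalyst control; the ligand enantiomer is chosen to give R).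

**Compound list**

1 | geraniol, (2E)-3,7-dimethylocta-2,6-dien-1-ol | CC(C)=CCC/C(C)=C/CO | starting material
2 | [(2R,3R)-3-methyl-3-(4-methylpent-3-en-1-yl)oxiran-2-yl]methanol | CC(C)=CCC[C@@]1(C)O[C@@H]1CO | intermediate
3 | (2S,3R)-3-methyl-3-(4-methylpent-3-en-1-yl)oxirane-2-carbaldehyde | CC(C)=CCC[C@@]1(C)O[C@@H]1C=O | intermediate
4 | (2S,3R)-3-methyl-3-(4-methylpent-3-en-1-yl)oxirane-2-carboxylic acid | CC(C)=CCC[C@@]1(C)O[C@@H]1C(=O)O | intermediate
5 | methyl (2S,3R)-3-methyl-3-(4-methylpent-3-en-1-yl)oxirane-2-carboxylate | CC(C)=CCC[C@@]1(C)O[C@@H]1C(=O)OC | intermediate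
6 | methyl (1S,2R,5R)-2-methyl-5-(prop-1-en-2-yl)-2-[(trimethylsilyl)oxy]cyclopentane-1-carboxylate | C=C(C)[C@@H]1CC[C@@](C)(O[Si](C)(C)C)[C@H]1C(=O)OC | intermediate
7 | (1S,2R,5R)-2-methyl-5-(prop-1-en-2-yl)-2-[(trimethylsilyl)oxy]cyclopentane-1-carbaldehyde | C=C(C)[C@@H]1CC[C@@](C)(O[Si](C)(C)C)[C@H]1C=O | intermediate
8 | (2S)-2-methylbutanoic acid | CC[C@H](C)C(=O)O | starting material
9 | 2-methylbenzene-1,3,5-triol | Cc1c(O)cc(O)cc1O | starting material
10 | (2S)-2-methylbutanoyl chloride | CC[C@H](C)C(=O)Cl | intermediate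
11 | (2S)-2-methyl-1-(2,4,6-trihydroxy-3-methylphenyl)butan-1-one | CC[C@H](C)C(=O)c1c(O)cc(O)c(C)c1O | intermediate
12 | (2S)-2-methyl-1-[2,4,6-trihydroxy-3-methyl-5-({(1S,2R,5R)-2-methyl-5-(prop-1-en-2-yl)-2-[(trimethylsilyl)oxy]cyclopentyl}methyl)phenyl]butan-1-one | C=C(C)[C@@H]1CC[C@@](C)(O[Si](C)(C)C)[C@H]1Cc1c(O)c(C)c(O)c(C(=O)[C@@H](C)CC)c1O | intermediate
13 | (2S)-1-(2,4,6-trihydroxy-3-{[(1S,2R,5R)-2-hydroxy-2-methyl-5-(prop-1-en-2-yl)cyclopentyl]methyl}-5-methylphenyl)-2-methylbutan-1-one | C=C(C)[C@@H]1CC[C@@](C)(O)[C@H]1Cc1c(O)c(C)c(O)c(C(=O)[C@@H](C)CC)c1O | intermediate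
14 | tert-butyl 3-methylbut-2-en-1-yl carbonate | CC(C)=CCOC(=O)OC(C)(C)C | starting material
15 | (6R)-3,5-dihydroxy-4-{[(1S,2R,5R)-2-hydroxy-2-methyl-5-(prop-1-en-2-yl)cyclopentyl]methyl}-6-methyl-2-[(2S)-2-methylbutanoyl]-6-(3-methylbut-2-en-1-yl)cyclohexa-2,4-dien-1-one | C=C(C)[C@@H]1CC[C@@](C)(O)[C@H]1CC1=C(O)[C@@](C)(CC=C(C)C)C(=O)C(C(=O)[C@@H](C)CC)=C1O | target

**Step count and risks**

Total step count: 8. Longest linear sequence: 7 steps (1, 2, 3, 4, 5, 7, 8); step 6 is a one-step side branch.

Steps most likely to fail: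

1. Step 4. The α-ester radical may be reduced by trivalent titanium before it cyclises (deoxygenation to the dienoate or an uncyclised hydroxy ester), or the olefin may add with poor facial selectivity at the new isopropenyl-bearing carbon. The fallback closes the same bond by polar chemistry. Setting out from 5, SmI2 in THF/MeOH at −78 °C should cleave the C2–O bond reductively to methyl (3R)-3-hydroxy-3,7-dimethyloct-6-enoate F1. Allylic oxidation of the (E)-methyl group (SeO2 cat., tBuOOH, CH2Cl2) should give methyl (3R,6E)-3,8-dihydroxy-3,7-dimethyloct-6-enoate F2, and Corey–Kim chlorination (N-chlorosuccinimide, Me2S, CH2Cl2, −20 °C) the allylic chloride methyl (3R,6E)-8-chloro-3-hydroxy-3,7-dimethyloct-6-enoate F3. The dianion (LDA 2.2 equiv, THF, −78 → −20 °C), held as a Fráter–Seebach-type chelate, should then cyclise by intramolecular SN2' alkylation to methyl (1S,2R,5R)-2-hydroxy-2-methyl-5-(prop-1-en-2-yl)cyclopentane-1-carboxylate F4. Silylation (Me3SiCl, imidazole, DMF) returns the route to 6.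

2. Step 8. Prenylation may go to oxygen, to the other alkyl-bearing ring carbon or to the branched allyl terminus, and the ligand may differentiate the two ring faces poorly because the two flanks of the reacting carbon differ only remotely. The fallback gives up catalyst control: setting out from 13, alkylation with prenyl bromide (NaOMe, MeOH, 0 °C) should give 15 together with its epimer at the quaternary ring carbon, (6S)-3,5-dihydroxy-4-{[(1S,2R,5R)-2-hydroxy-2-methyl-5-(prop-1-en-2-yl)cyclopentyl]methyl}-6-methyl-2-[(2S)-2-methylbutanoyl]-6-(3-methylbut-2-en-1-yl)cyclohexa-2,4-dien-1-one F5. The two diastereomers are separated by preparative HPLC, which returns the route to 15.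

3. Step 7. The hindered α-branched aldehyde may condense sluggishly, and the ortho-quinone methide may be captured by a second molecule of 11 (diarylmethane formation) faster than by hydride. The fallback reverses the order of the last two operations. Setting out from 11, the palladium-catalysed asymmetric dearomative prenylation with 14 (conditions of step 8, ligand enantiomer as required for 6R) is run first and should give the cyclic 1,3-dione (6R)-3,5-dihydroxy-6-methyl-2-[(2S)-2-methylbutanoyl]-6-(3-methylbut-2-en-1-yl)cyclohexa-2,4-dien-1-one F6, whose ring CH is a more acidic and less crowded carbon nucleophile. Its proline/Hantzsch ester reductive alkylation with 7 should give the silyl ether of the target, (6R)-3,5-dihydroxy-6-methyl-2-[(2S)-2-methylbutanoyl]-6-(3-methylbut-2-en-1-yl)-4-({(1S,2R,5R)-2-methyl-5-(prop-1-en-2-yl)-2-[(trimethylsilyl)oxy]cyclopentyl}methyl)cyclohexa-2,4-dien-1-one F7, and PPTS/MeOH returns the route to 15.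

Further compounds
F1 | step 4 | methyl (3R)-3-hydroxy-3,7-dimethyloct-6-enoate | CC(C)=CCC[C@@](C)(O)CC(=O)OC
F2 | step 4 | methyl (3R,6E)-3,8-dihydroxy-3,7-dimethyloct-6-enoate | OC/C(C)=C/CC[C@@](C)(O)CC(=O)OC
F3 | step 4 | methyl (3R,6E)-8-chloro-3-hydroxy-3,7-dimethyloct-6-enoate | ClC/C(C)=C/CC[C@@](C)(O)CC(=O)OC
F4 | step 4 | methyl (1S,2R,5R)-2-hydroxy-2-methyl-5-(prop-1-en-2-yl)cyclopentane-1-carboxylate | C=C(C)[C@@H]1CC[C@@](C)(O)[C@H]1C(=O)OC
F5 | step 8 | (6S)-3,5-dihydroxy-4-{[(1S,2R,5R)-2-hydroxy-2-methyl-5-(prop-1-en-2-yl)cyclopentyl]methyl}-6-methyl-2-[(2S)-2-methylbutanoyl]-6-(3-methylbut-2-en-1-yl)cyclohexa-2,4-dien-1-one | C=C(C)[C@@H]1CC[C@@](C)(O)[C@H]1CC1=C(O)[C@](C)(CC=C(C)C)C(=O)C(C(=O)[C@@H](C)CC)=C1O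
F6 | step 7 | (6R)-3,5-dihydroxy-6-methyl-2-[(2S)-2-methylbutanoyl]-6-(3-methylbut-2-en-1-yl)cyclohexa-2,4-dien-1-one | C1=C(O)[C@@](C)(CC=C(C)C)C(=O)C(C(=O)[C@@H](C)CC)=C1O
F7 | step 7 | (6R)-3,5-dihydroxy-6-methyl-2-[(2S)-2-methylbutanoyl]-6-(3-methylbut-2-en-1-yl)-4-({(1S,2R,5R)-2-methyl-5-(prop-1-en-2-yl)-2-[(trimethylsilyl)oxy]cyclopentyl}methyl)cyclohexa-2,4-dien-1-one | C=C(C)[C@@H]1CC[C@@](C)(O[Si](C)(C)C)[C@H]1CC1=C(O)[C@@](C)(CC=C(C)C)C(=O)C(C(=O)[C@@H](C)CC)=C1O
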